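**Retrosynthetic overview**
- The target is three butyrylphloroglucinol units tied by two CH2 bridges and has no stereocentre. Ring A is a dienone (C1=O, C2 butyryl, C4 bridge, C6 gem-dimethyl). Ring B has C1 butyryl, C3 bridge to ring A and C5 bridge to ring C. Ring C has C1 butyryl, C3 bridge and C5 methyl.
- Last disconnection: the bond from the bridge CH2 on C3 of ring C to C5 of ring B. It is made by a deaminative, decarboxylative union of a ring C Mannich base with a ring A–ring B acid that carries CO2H on C5 of ring B. One operation forms the C–C bond, expels both activating groups as gases, rearomatises two rings and gives the unprotected target.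
- Enabling feature: the bridge CH2 sits on C3 of ring C between C2–OH and C4–OH, so CH2–NMe2 collapses to an o-quinone methide. C5 of ring B sits between C4–OH and C6–OH and is the alpha carbon of a masked cyclic beta-diketone, so a CO2H placed there is a vinylogous beta-keto acid that leaves as CO2 once that carbon is attacked.
- The same CO2H differentiates the two equivalent carbons C3 and C5 of phlorbutyrophenone. It goes on by Kolbe–Schmitt carboxylation, blocks C5 while the ring A enone is added at C3 at room temperature (second disconnection, C4 of ring A–CH2–C3 of ring B), and is consumed in the last step.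
- No ring is built: all three carbocycles are bought as phloroglucinols. Ring A is shaped first by dearomatising gem-dimethylation, ring A and ring B are joined next, and ring C is attached last.

Key step: step 8

Assumption: 2-methylphloroglucinol is taken as a purchasable starting material, and all keto/enol tautomers are drawn in the form used in the target SMILES.

Step 1
Reactants: 1 phloroglucinol (benzene-1,3,5-triol)
Product: 2 phlorbutyrophenone (1-(2,4,6-trihydroxyphenyl)butan-1-one)
Conditions: butyryl chloride, AlCl3, CH2Cl2/PhNO2, 0 to 40 °C; then ice/aq. HCl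
Reagents that add atoms: butyryl chloride, CCCC(=O)Cl
Why: Friedel–Crafts acylation of the very electron-rich ring, which stops after one acyl group because the chelated aryl ketone deactivates the remaining positions.

Step 2
Reactants: 2 phlorbutyrophenone
Product: 3 butyrylfilicinic acid (2-butanoyl-3,5-dihydroxy-6,6-dimethylcyclohexa-2,4-dien-1-one)
Conditions: NaOMe, MeI (about 2 equiv), MeOH, 0 °C to rt; then aq. HCl
Reagents that add atoms: iodomethane, CI
Why: Alkylative dearomatisation by double C-methylation of the phenoxide, in which the second methyl enters at the already methylated, more electron-rich carbon, makes it quaternary and locks the ring as the acylfilicinic acid enol, a known reaction of acylphloroglucinols.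

Step 3
Reactants: 3 butyrylfilicinic acid
Product: 4 ring A Mannich base (2-butanoyl-4-[(dimethylamino)methyl]-3,5-dihydroxy-6,6-dimethylcyclohexa-2,4-dien-1-one, inner salt)
Conditions: Me2NCH2NMe2, MeCN, 0 °C to rt; filter
Reagents that add atoms: bis(dimethylamino)methane, CN(C)CN(C)C
Why: Mannich reaction in which the acidic enol of 3 activates the aminal and the only C–H carbon of ring A (C4) takes up the CH2NMe2 unit, the inner salt separating from MeCN before it can lose amine.

Step 4
Reactants: 2 phlorbutyrophenone
Product: 5 3-butanoyl-2,4,6-trihydroxybenzoic acid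
Conditions: KHCO3 (large excess), H2O, CO2 blanket, 50 °C; then cold aq. HCl to pH 2
Reagents that add atoms: potassium hydrogencarbonate, [K+].OC([O-])=O (in equilibrium with carbon dioxide, O=C=O)
Why: Kolbe–Schmitt carboxylation under the aqueous hydrogencarbonate conditions that serve for phloroglucinols, in which the phenoxide attacks CO2 through one of its two equivalent C–H carbons and the product, now carrying an acyl and a carboxylate group, is too deactivated to react twice.

Step 5
Reactants: 4 ring A Mannich base; 5 3-butanoyl-2,4,6-trihydroxybenzoic acid
Product: 7 ring A–ring B acid (3-butanoyl-5-[(5-butanoyl-2,6-dihydroxy-3,3-dimethyl-4-oxocyclohexa-1,5-dien-1-yl)methyl]-2,4,6-trihydroxybenzoic acid), via ring A enone 6 (not isolated)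
Conditions: 1:1, THF, 20–25 °C, N2; then cold dilute HCl/EtOAc
Reagents that add atoms: none
Why: Amine loss from the protonated Mannich base gives enone 6, and Michael addition of the one C–H carbon of 5 followed by enolisation forms the bridge, the established way to methylene-bridged acylphloroglucinols, while the preference of electrophiles for a free C–H position of trihydroxybenzoic acids over the carboxyl-bearing one and the low temperature keep the CO2H in place.

Step 6
Reactants: 8 2-methylphloroglucinol (2-methylbenzene-1,3,5-triol)
Product: 9 methylphlorbutyrophenone (1-(2,4,6-trihydroxy-3-methylphenyl)butan-1-one)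
Conditions: butyryl chloride, AlCl3, CH2Cl2/PhNO2, 0 to 40 °C; then ice/aq. HCl
Reagents that add atoms: butyryl chloride, CCCC(=O)Cl
Why: Friedel–Crafts acylation at one of the two equivalent free carbons of 8, self-limiting for the same reason as in step 1.

Step 7
Reactants: 9 methylphlorbutyrophenone
Product: 10 ring C Mannich base (1-{3-[(dimethylamino)methyl]-2,4,6-trihydroxy-5-methylphenyl}butan-1-one)
Conditions: Me2NCH2NMe2, EtOH, rt to 40 °C
Reagents that add atoms: bis(dimethylamino)methane, CN(C)CN(C)C
Why: Mannich reaction at the single remaining C–H carbon of ring C, ortho and para to hydroxyl groups, giving a storable aromatic Mannich base.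

Step 8
Reactants: 7 ring A–ring B acid; 10 ring C Mannich base
Product: 13 target trimer CNP0086105.0 (2-butanoyl-4-({3-butanoyl-5-[(3-butanoyl-2,4,6-trihydroxy-5-methylphenyl)methyl]-2,4,6-trihydroxyphenyl}methyl)-3,5-dihydroxy-6,6-dimethylcyclohexa-2,4-dien-1-one), via o-quinone methide 11 (not isolated), via dienone acid 12 (not isolated)
Conditions: 1:1.05, 1,4-dioxane, 80–85 °C, slow N2 stream, no added base; then cold dilute HCl/EtOAc
Reagents that add atoms: none
Why: Proposed new method: the CO2H of 7 protonates the NMe2 group of 10, the ammonium group leaves across C3–CH2 of ring C under push from a flanking C2 or C4 hydroxyl to give o-quinone methide 11, the carboxyl-bearing C5 of ring B (alpha carbon of a cyclic vinylogous beta-keto acid, set between C4–OH and C6–OH) adds to the exocyclic CH2 so that ring C rearomatises, and dienone acid 12 then loses CO2 so that ring B rearomatises. The closest known reaction types are the thermal Mannich-base o-quinone methide alkylation used to bridge acylphloroglucinols and the decarboxylative Michael addition of aliphatic beta-keto acids to o-quinone methides; the ipso, decarboxylative variant on a trihydroxybenzoic acid is the new element, backed by the known ipso displacement of CO2 from such acids by protons, halogens and diazonium ions. No ring is closed and no stereocentre is left, since the quaternary carbon of 12 forms as a racemate and becomes planar again when CO2 leaves. Site selectivity is built into the substrates: every other ring carbon of 7, 10 and 11 is substituted, capture of 11 at oxygen, nitrogen or an alkyl-bearing carbon is reversible, and only capture at C5 is made irreversible by loss of CO2. Should a proton reach C5 before 11 does, CO2 is lost first and the same carbon remains the only open nucleophilic site, so both timings lead to 13. The step also needs the ring A–ring B bridge to stay intact, which is served by the absence of added base, the single equivalent of volatile amine being swept out together with CO2 by the nitrogen stream.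

**Compound list**
1 | phloroglucinol (benzene-1,3,5-triol) | Oc1cc(O)cc(O)c1 | starting material
2 | phlorbutyrophenone (1-(2,4,6-trihydroxyphenyl)butan-1-one) | CCCC(=O)c1c(O)cc(O)cc1O | intermediate
3 | butyrylfilicinic acid (2-butanoyl-3,5-dihydroxy-6,6-dimethylcyclohexa-2,4-dien-1-one) | CCCC(=O)C1=C(O)C=C(O)C(C)(C)C1=O | intermediate
4 | ring A Mannich base (2-butanoyl-4-[(dimethylamino)methyl]-3,5-dihydroxy-6,6-dimethylcyclohexa-2,4-dien-1-one) | CCCC(=O)C1=C(O)C(CN(C)C)=C(O)C(C)(C)C1=O | intermediate
5 | 3-butanoyl-2,4,6-trihydroxybenzoic acid | CCCC(=O)c1c(O)cc(O)c(C(=O)O)c1O | intermediate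
6 | ring A enone (2-butanoyl-3-hydroxy-6,6-dimethyl-4-methylidenecyclohex-2-ene-1,5-dione) | CCCC(=O)C1=C(O)C(=C)C(=O)C(C)(C)C1=O | intermediate
7 | ring A–ring B acid (3-butanoyl-5-[(5-butanoyl-2,6-dihydroxy-3,3-dimethyl-4-oxocyclohexa-1,5-dien-1-yl)methyl]-2,4,6-trihydroxybenzoic acid) | CCCC(=O)C1=C(O)C(Cc2c(O)c(C(=O)O)c(O)c(C(=O)CCC)c2O)=C(O)C(C)(C)C1=O | intermediate
8 | 2-methylphloroglucinol (2-methylbenzene-1,3,5-triol) | Cc1c(O)cc(O)cc1O | starting material
9 | methylphlorbutyrophenone (1-(2,4,6-trihydroxy-3-methylphenyl)butan-1-one) | CCCC(=O)c1c(O)cc(O)c(C)c1O | intermediate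
10 | ring C Mannich base (1-{3-[(dimethylamino)methyl]-2,4,6-trihydroxy-5-methylphenyl}butan-1-one) | CCCC(=O)c1c(O)c(C)c(O)c(CN(C)C)c1O | intermediate
11 | ring C o-quinone methide (2-butanoyl-3,5-dihydroxy-4-methyl-6-methylidenecyclohexa-2,4-dien-1-one) | CCCC(=O)C1=C(O)C(C)=C(O)C(=C)C1=O | intermediate
12 | dienone acid (ring B dearomatised; its C5 is quaternary and carries CO2H and the CH2–ring C group; racemic, transient) | CCCC(=O)C1=C(O)C(CC2=C(O)C(C(=O)O)(Cc3c(O)c(C)c(O)c(C(=O)CCC)c3O)C(=O)C(C(=O)CCC)=C2O)=C(O)C(C)(C)C1=O | intermediate
13 | target CNP0086105.0 | CCCC(=O)C1=C(O)C(Cc2c(O)c(Cc3c(O)c(C)c(O)c(C(=O)CCC)c3O)c(O)c(C(=O)CCC)c2O)=C(O)C(C)(C)C1=O | target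

**Step count:** 8 steps in total. The longest linear sequence is 5 steps (steps 1, 2, 3, 5, 8).

**Steps most likely to fail**

1. **Step 8 (proposed new method).**
 - Risk: release of the o-quinone methide and loss of CO2 may fall out of step, so that the quinone methide dimerises. The warm, amine-containing medium may also start retro-Michael exchange of the ring A–ring B bridge.
 - Fallback (sets out from 7 and 10, comes back at 13): the two events are separated and the coupling is run cold, all by known chemistry. 7 is protodecarboxylated (wet 1,4-dioxane, trace HCl, 60 °C) to the C–H dimer 2-butanoyl-4-[(3-butanoyl-2,4,6-trihydroxyphenyl)methyl]-3,5-dihydroxy-6,6-dimethylcyclohexa-2,4-dien-1-one F1. 10 is quaternised with MeI in acetone to the benzyltrimethylammonium iodide [3-butanoyl-2,4,6-trihydroxy-5-methylphenyl]methyl-trimethylammonium iodide F2. F1 and F2 are combined with NaHCO3 in aqueous MeCN at room temperature, where the phenoxide of F2 expels NMe3 to give 11, which the one free carbon of F1 takes up to give 13.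

2. **Step 4.**
 - Risk: the carboxylation equilibrium may lie on the side of the deactivated acylphenol, or CO2 may be lost again on acidification.
 - Fallback (sets out from 1, comes back at 5): the order of the two substitutions is reversed. 1, the standard substrate for aqueous KHCO3 carboxylation, is converted into 2,4,6-trihydroxybenzoic acid F3. Carboxylate alkylation (BnBr, KHCO3, DMF) gives benzyl 2,4,6-trihydroxybenzoate F4. Friedel–Crafts acylation (butyric anhydride, BF3·OEt2, 60 °C) gives benzyl 3-butanoyl-2,4,6-trihydroxybenzoate F5. Hydrogenolysis (H2, Pd/C, EtOAc, rt) then frees 5 without base or heat.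

3. **Step 5.**
 - Risk: early loss of amine from the ring A Mannich base may let ring A material capture the enone. Attack at the carboxyl-bearing carbon may also cause premature loss of CO2 and a second alkylation.
 - Fallback (sets out from 5 and 3, comes back at 7): donor and acceptor roles are exchanged. 5 is aminomethylated at its one free carbon with bis(dimethylamino)methane to the storable inner salt 3-butanoyl-5-[(dimethylamino)methyl]-2,4,6-trihydroxybenzoic acid F6. Gentle warming of F6 with 3 in THF (about 45 °C) releases the ring B o-quinone methide 3-butanoyl-2,4-dihydroxy-5-methylidene-6-oxocyclohexa-1,3-diene-1-carboxylic acid F7. F7 has no free nucleophilic carbon of its own, and the only C–H carbon of ring A takes it up to give 7.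

**Further compounds**
F1 | step 8 | 2-butanoyl-4-[(3-butanoyl-2,4,6-trihydroxyphenyl)methyl]-3,5-dihydroxy-6,6-dimethylcyclohexa-2,4-dien-1-one | CCCC(=O)C1=C(O)C(Cc2c(O)cc(O)c(C(=O)CCC)c2O)=C(O)C(C)(C)C1=O
F2 | step 8 | [3-butanoyl-2,4,6-trihydroxy-5-methylphenyl]methyl-trimethylammonium iodide | CCCC(=O)c1c(O)c(C)c(O)c(C[N+](C)(C)C)c1O.[I-]
F3 | step 4 | 2,4,6-trihydroxybenzoic acid | O=C(O)c1c(O)cc(O)cc1O
F4 | step 4 | benzyl 2,4,6-trihydroxybenzoate | O=C(OCc1ccccc1)c1c(O)cc(O)cc1O
F5 | step 4 | benzyl 3-butanoyl-2,4,6-trihydroxybenzoate | CCCC(=O)c1c(O)cc(O)c(C(=O)OCc2ccccc2)c1O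
F6 | step 5 | 3-butanoyl-5-[(dimethylamino)methyl]-2,4,6-trihydroxybenzoic acid | CCCC(=O)c1c(O)c(CN(C)C)c(O)c(C(=O)O)c1O
F7 | step 5 | 3-butanoyl-2,4-dihydroxy-5-methylidene-6-oxocyclohexa-1,3-diene-1-carboxylic acid | CCCC(=O)C1=C(O)C(=C)C(=O)C(C(=O)O)=C1O
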